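The synthesis rests on disconnecting the C1–C6 bond of the cyclohexane, exploiting the homoallylic alcohol unit C6(O)–C1–C7(=C14H2) of that ring. The oxirane (C3–O–C4) and the C5 oxygen are set first on a butenolide template and carried in an acyclic chain. In the key step the (Z)-alkenyl iodide of epoxy aldehyde 25 is converted by Pd-catalysed borylmethylation into a (Z)-allylboronate that adds at once to the C6 aldehyde. This one operation closes the six-membered carbocycle (the last ring made), creates the exocyclic C7=C14 methylene and sets C1 and C6, both cis to the C5 oxygen. Desilylation and double angeloylation complete the target.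

Key step: step 16

Remark (numbering used throughout): ring C1–C6, with C1 bearing the side chain, C2 = CH2, C3/C4 the oxirane carbons (CH3 on C4), and C5 and C6 oxygenated; C7 is the alkene carbon on C1, C14 its CH2 terminus, C8 the acetoxy carbon, C9–C11 the prenyl unit. PMB = 4-methoxybenzyl, TBS = tert-butyldimethylsilyl, Bpin = pinacolatoboryl.

Assumption: the facial sense of the two catalyst-controlled steps (1 and 9) is taken from the accepted models for these catalysts; should the opposite sense be found, the antipodal ligand is used. Aldehyde 1 is taken as a catalogue compound.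

Step 1
Reactants: 1 2-[(4-methoxybenzyl)oxy]acetaldehyde; 2 methyl propiolate
Product: 4 methyl (S)-4-hydroxy-5-(PMB-oxy)pent-2-ynoate, via zinc acetylide 3 (not isolated)
Conditions: (S,S)-ProPhenol (10 mol %), Me2Zn, toluene, 0 °C; aq. NH4Cl
Reagents that add atoms: none
Why: Zinc–ProPhenol (Trost) asymmetric alkynylation, in which the dinuclear zinc catalyst delivers the zinc acetylide to one aldehyde face and so should set the C5 carbinol as (S).

Step 2
Reactants: 4 methyl (S)-4-hydroxy-5-(PMB-oxy)pent-2-ynoate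
Product: 6 (S)-4-methyl-5-(PMB-oxymethyl)furan-2(5H)-one, via Z-enoate 5 (not isolated)
Conditions: Me2CuLi (from MeLi, CuI), THF, −78 °C; aq. NH4Cl, then rt
Reagents that add atoms: lithium dimethylcuprate [Li+].C[Cu-]C
Why: Syn carbocupration of the ynoate (Corey–Katzenellenbogen cuprate addition) puts CH3 on C4 and leaves C5 cis to the ester, so the (Z)-γ-hydroxy enoate should lactonise to the butenolide; C5 is untouched.

Step 3
Reactants: 6 (S)-4-methyl-5-(PMB-oxymethyl)furan-2(5H)-one
Product: 7 (1R,4R,5R)-5-methyl-4-(PMB-oxymethyl)-3,6-dioxabicyclo[3.1.0]hexan-2-one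
Conditions: aq. NaOCl, pyridine, 0 °C → rt
Reagents that add atoms: sodium hypochlorite [Na+].[O-]Cl
Why: Nucleophilic (Weitz–Scheffer-type) epoxidation of the butenolide should occur on the face anti to the C5 CH2OPMB group, which sets C3 and C4 relative to C5 by substrate control.

Step 4
Reactants: 7 (1R,4R,5R)-5-methyl-4-(PMB-oxymethyl)-3,6-dioxabicyclo[3.1.0]hexan-2-one
Product: 8 (1R)-1-[(2R,3S)-3-(hydroxymethyl)-2-methyloxiran-2-yl]-2-(PMB-oxy)ethan-1-ol
Conditions: NaBH4, EtOH, 0 °C
Reagents that add atoms: none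
Why: Borohydride reduction of the α-oxygenated lactone to the diol should leave the oxirane and all three stereocentres unchanged.

Step 5
Reactants: 8 (1R)-1-[(2R,3S)-3-(hydroxymethyl)-2-methyloxiran-2-yl]-2-(PMB-oxy)ethan-1-ol
Product: 9 primary (C2) tosylate of diol 8
Conditions: TsCl (1.05 equiv), Et3N, DMAP (cat.), CH2Cl2, −10 °C
Reagents that add atoms: 4-toluenesulfonyl chloride Cc1ccc(cc1)S(=O)(=O)Cl
Why: Selective sulfonylation of the primary C2 hydroxyl over the secondary C5 hydroxyl, which is hindered by the adjacent quaternary C4.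

Step 6
Reactants: 9 primary (C2) tosylate of diol 8
Product: 10 C5 TBS ether of tosylate 9
Conditions: TBSOTf, 2,6-lutidine, CH2Cl2, −78 → 0 °C
Reagents that add atoms: tert-butyldimethylsilyl triflate CC(C)(C)[Si](C)(C)OS(=O)(=O)C(F)(F)F
Why: Silyl ether formation with the silyl triflate protects the C5 oxygen, which would otherwise displace the cis-disposed C2 leaving group under the basic coupling conditions.

Step 7
Reactants: 11 4-methylpent-3-enoic acid
Product: 13 N-methoxy-N,4-dimethylpent-3-enamide, via acyl imidazole 12 (not isolated)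
Conditions: CDI, CH2Cl2, rt; then MeNHOMe·HCl
Reagents that add atoms: N,O-dimethylhydroxylamine hydrochloride CNOC.Cl
Why: Amide formation through the acyl imidazole (CDI activation) should give the Weinreb amide under conditions mild enough to keep the β,γ-double bond in place.

Step 8
Reactants: 13 N-methoxy-N,4-dimethylpent-3-enamide; 14 ethynyltrimethylsilane
Product: 16 6-methyl-1-(trimethylsilyl)hept-5-en-1-yn-3-one, via lithium acetylide 15 (not isolated)
Conditions: 14, n-BuLi, THF, −78 °C; then 13, −78 → 0 °C; aq. NH4Cl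
Reagents that add atoms: none
Why: Weinreb ketone synthesis, in which the chelated tetrahedral adduct stops the acetylide addition at the ynone stage.

Step 9
Reactants: 16 6-methyl-1-(trimethylsilyl)hept-5-en-1-yn-3-one
Product: 17 (S)-6-methyl-1-(trimethylsilyl)hept-5-en-1-yn-3-ol
Conditions: Ru[(S,S)-TsDPEN](p-cymene) (1 mol %), i-PrOH, rt
Reagents that add atoms: none
Why: Noyori asymmetric transfer hydrogenation of an ynone under base-free conditions; the catalyst differentiates alkynyl from alkyl and should deliver hydride to give the (S)-carbinol at C8.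

Step 10
Reactants: 17 (S)-6-methyl-1-(trimethylsilyl)hept-5-en-1-yn-3-ol
Product: 18 (S)-6-methylhept-5-en-1-yn-3-ol
Conditions: K2CO3, MeOH, rt
Reagents that add atoms: none
Why: Base-mediated protodesilylation (methanolysis) of the alkynylsilane frees the terminal alkyne without touching C8.

Step 11
Reactants: 18 (S)-6-methylhept-5-en-1-yn-3-ol; 10 C5 TBS ether of tosylate 9
Product: 20 (4S)-1-[(2S,3S)-3-{(1R)-1-(TBS-oxy)-2-(PMB-oxy)ethyl}-3-methyloxiran-2-yl]-7-methyloct-6-en-2-yn-4-ol, via dilithium salt 19 (not isolated)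
Conditions: 18, n-BuLi (2.1 equiv), THF, −78 → −20 °C; DMPU, then 10, −20 °C → rt
Reagents that add atoms: none
Why: SN2 alkylation of the acetylide carbon of the alkoxide–acetylide dianion by the primary tosylate should form C1–C2, the hindered trisubstituted oxirane being inert to acetylides without a Lewis acid.

Step 12
Reactants: 20 coupled enynol (C1≡C7, free C8–OH)
Product: 22 (Z)-C7 iodide of the C1=C7 alkene with free C8–OH (3S,4S,5R,8S), via alkenylstannane 21 (not isolated)
Conditions: [Cp*RuCl]4 (2 mol %), Bu3SnH, CH2Cl2, rt; then I2 (1.0 equiv), 0 °C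
Reagents that add atoms: iodine II
Why: Hydroxyl-directed ruthenium-catalysed trans-hydrostannation should place tin on C7 (proximal to the C8 hydroxyl) and H on C1 in anti fashion, and iododestannylation with retention then gives the alkenyl iodide with iodine cis to C2.

Step 13
Reactants: 22 (Z)-alkenyl iodide with free C8–OH
Product: 23 C8 acetate of iodide 22
Conditions: Ac2O, pyridine, DMAP (cat.), CH2Cl2, 0 °C → rt
Reagents that add atoms: acetic anhydride CC(=O)OC(C)=O
Why: DMAP-catalysed acetylation of the secondary allylic alcohol installs the C8 acetate of the target with retention at C8.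

Step 14
Reactants: 23 C8 acetate of iodide 22
Product: 24 primary C6 alcohol (PMB removed)
Conditions: DDQ, CH2Cl2/pH 7 buffer, 0 °C
Reagents that add atoms: none
Why: Oxidative PMB ether cleavage by DDQ is selective for the electron-rich benzyl ether and should spare silyl ether, acetate, oxirane and alkenyl iodide.

Step 15
Reactants: 24 primary C6 alcohol
Product: 25 epoxy aldehyde (C6 aldehyde, C5–OTBS, C3/C4 oxirane, (Z)-C7 iodide, C8–OAc; 3S,4S,5S,8S)
Conditions: Dess–Martin periodinane, NaHCO3, CH2Cl2, 0 °C → rt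
Reagents that add atoms: none
Why: Buffered Dess–Martin oxidation should give the α-silyloxy aldehyde without epimerising C5.

Step 16
Reactants: 25 epoxy aldehyde
Product: 28 all-cis cyclohexanol (1S,3S,4S,5R,6R,8S) with C6–OH and C5–OTBS, via allylboronate 26 (not isolated), via borate ester 27 (not isolated)
Conditions: IZnCH2Bpin (1.5 equiv, from ICH2Bpin and Zn dust), Pd(PPh3)4 (5 mol %), THF, rt; aq. NaHCO3 work-up
Reagents that add atoms: [(pinacolatoboryl)methyl]zinc iodide I[Zn]CB1OC(C)(C)C(C)(C)O1
Why: Pd(0) inserts into the C7–I bond with retention, and transmetalation from the α-boryl alkylzinc followed by reductive elimination gives (Z)-allylboronate 26 with C14H2–B cis to C2, which adds through C1 to the C6 aldehyde via a closed six-membered chair transition state (B–O–C6–C1–C7–C14) to give borate 27, hydrolysed on work-up. The closest known reactions are the Knochel–Miyaura Negishi coupling of alkenyl halides with borylmethylzinc reagents and the Hoffmann-type intramolecular allylboration of ω-oxo allylboronates. The carbocycle C1–C6 closes by a 6-exo-trig addition to the carbonyl (new bond C1–C6), and the allyl transposition leaves C7=C14 exocyclic. C1 and C6 are set cis to each other by the Z geometry of the allylboronate (C2 axial and C5 equatorial on the allylboration chair, a cis-decalin-like bicyclic transition state), and both are set cis to C5–OTBS because that group sits pseudo-equatorial and anti to the incoming C1 (Felkin–Anh), as for Z-crotylboronates with α-alkoxy aldehydes. The step needs oxidative addition at C–I to outrun ionisation of the C8 allylic acetate and needs the alkene geometry to be retained; the first is secured by the high reactivity of the alkenyl iodide at room temperature with only a small excess of zinc reagent, the second by the stereospecific coupling and the configurational stability of pinacol allylboronates.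

Step 17
Reactants: 28 all-cis cyclohexanol with C5–OTBS
Product: 29 C5,C6 cis-diol (1S,3S,4R,5R,6R,8S)
Conditions: TBAF, AcOH, THF, rt
Reagents that add atoms: none
Why: Buffered fluoride desilylation should spare the acetate and the oxirane, and a possible 1,2-silyl shift to C6–O is inconsequential because both oxygens end up free.

Step 18
Reactants: 29 C5,C6 cis-diol
Product: 31 target CNP0188566.2, via mono-angelate 30 (not isolated)
Conditions: angelic acid, 2,4,6-trichlorobenzoyl chloride, Et3N, toluene, rt; then 29, 80 °C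
Reagents that add atoms: angelic acid C/C=C(/C)C(=O)O
Why: Yamaguchi-type esterification through the angelic 2,4,6-trichlorobenzoic mixed anhydride without DMAP should acylate both hindered secondary alcohols while avoiding Z-to-E isomerisation to tiglate; either mono-ester converges on 31.

Compound list

1 | 2-[(4-methoxybenzyl)oxy]acetaldehyde | O=CCOCc1ccc(OC)cc1 | starting material
2 | methyl propiolate | C#CC(=O)OC | starting material
3 | methyl(3-methoxy-3-oxoprop-1-yn-1-yl)zinc, zinc acetylide of 2 | COC(=O)C#C[Zn]C | intermediate (not isolated)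
4 | methyl (S)-4-hydroxy-5-(PMB-oxy)pent-2-ynoate | COC(=O)C#C[C@H](O)COCc1ccc(OC)cc1 | intermediate
5 | methyl (2Z,4S)-4-hydroxy-3-methyl-5-(PMB-oxy)pent-2-enoate | COC(=O)/C=C(/C)[C@H](O)COCc1ccc(OC)cc1 | intermediate (not isolated)
6 | (S)-4-methyl-5-(PMB-oxymethyl)furan-2(5H)-one | O=C1C=C(C)[C@@H](COCc2ccc(OC)cc2)O1 | intermediate
7 | (1R,4R,5R)-5-methyl-4-(PMB-oxymethyl)-3,6-dioxabicyclo[3.1.0]hexan-2-one, oxirane trans to CH2OPMB | O=C1[C@@H]2O[C@]2(C)[C@H](O1)COCc3ccc(OC)cc3 | intermediate
8 | (1R)-1-[(2R,3S)-3-(hydroxymethyl)-2-methyloxiran-2-yl]-2-(PMB-oxy)ethan-1-ol | OC[C@@H]1O[C@]1(C)[C@H](O)COCc2ccc(OC)cc2 | intermediate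
9 | {(2S,3R)-3-[(1R)-1-hydroxy-2-(PMB-oxy)ethyl]-3-methyloxiran-2-yl}methyl 4-methylbenzenesulfonate | Cc1ccc(cc1)S(=O)(=O)OC[C@@H]2O[C@]2(C)[C@H](O)COCc3ccc(OC)cc3 | intermediate
10 | {(2S,3S)-3-[(1R)-1-(TBS-oxy)-2-(PMB-oxy)ethyl]-3-methyloxiran-2-yl}methyl 4-methylbenzenesulfonate | Cc1ccc(cc1)S(=O)(=O)OC[C@@H]2O[C@]2(C)[C@H](O[Si](C)(C)C(C)(C)C)COCc3ccc(OC)cc3 | intermediate
11 | 4-methylpent-3-enoic acid | CC(C)=CCC(=O)O | starting material
12 | 1-(4-methylpent-3-enoyl)imidazole | CC(C)=CCC(=O)n1ccnc1 | intermediate (not isolated)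
13 | N-methoxy-N,4-dimethylpent-3-enamide | CON(C)C(=O)CC=C(C)C | intermediate
14 | ethynyltrimethylsilane | C#C[Si](C)(C)C | starting material
15 | lithium (trimethylsilyl)acetylide | [Li]C#C[Si](C)(C)C | intermediate (not isolated)
16 | 6-methyl-1-(trimethylsilyl)hept-5-en-1-yn-3-one | CC(C)=CCC(=O)C#C[Si](C)(C)C | intermediate
17 | (S)-6-methyl-1-(trimethylsilyl)hept-5-en-1-yn-3-ol | C[Si](C)(C)C#C[C@H](CC=C(C)C)O | intermediate
18 | (S)-6-methylhept-5-en-1-yn-3-ol | C#C[C@H](CC=C(C)C)O | intermediate
19 | dilithium alkoxide–acetylide of 18 | [Li]C#C[C@H](CC=C(C)C)O[Li] | intermediate (not isolated)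
20 | (4S)-1-[(2S,3S)-3-{(1R)-1-(TBS-oxy)-2-(PMB-oxy)ethyl}-3-methyloxiran-2-yl]-7-methyloct-6-en-2-yn-4-ol (3S,4S,5R,8S) | CC(C)=CC[C@H](O)C#CC[C@@H]1O[C@]1(C)[C@H](O[Si](C)(C)C(C)(C)C)COCc2ccc(OC)cc2 | intermediate
21 | (Z)-C7 tributylstannane of the C1=C7 alkene, tin cis to C2, free C8–OH (3S,4S,5R,8S) | CC(C)=CC[C@H](O)/C(=C/C[C@@H]1O[C@]1(C)[C@H](O[Si](C)(C)C(C)(C)C)COCc2ccc(OC)cc2)[Sn](CCCC)(CCCC)CCCC | intermediate (not isolated)
22 | (2Z,4S)-3-iodo-1-[(2S,3S)-3-{(1R)-1-(TBS-oxy)-2-(PMB-oxy)ethyl}-3-methyloxiran-2-yl]-7-methylocta-2,6-dien-4-ol | CC(C)=CC[C@H](O)/C(I)=C/C[C@@H]1O[C@]1(C)[C@H](O[Si](C)(C)C(C)(C)C)COCc2ccc(OC)cc2 | intermediate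
23 | C8 acetate of 22 (3S,4S,5R,8S; Z) | CC(C)=CC[C@H](OC(C)=O)/C(I)=C/C[C@@H]1O[C@]1(C)[C@H](O[Si](C)(C)C(C)(C)C)COCc2ccc(OC)cc2 | intermediate
24 | primary C6 alcohol: 23 without PMB (3S,4S,5R,8S; Z) | CC(C)=CC[C@H](OC(C)=O)/C(I)=C/C[C@@H]1O[C@]1(C)[C@H](O[Si](C)(C)C(C)(C)C)CO | intermediate
25 | epoxy aldehyde: C6 aldehyde, C5–OTBS, C3/C4 oxirane, (Z)-C7 iodide, C8–OAc (3S,4S,5S,8S) | CC(C)=CC[C@H](OC(C)=O)/C(I)=C/C[C@@H]1O[C@]1(C)[C@H](O[Si](C)(C)C(C)(C)C)C=O | intermediate
26 | allylboronate aldehyde: 25 with CH2Bpin in place of I, C14 cis to C2 (3S,4S,5S,8S) | CC(C)=CC[C@H](OC(C)=O)/C(CB2OC(C)(C)C(C)(C)O2)=C/C[C@@H]1O[C@]1(C)[C@H](O[Si](C)(C)C(C)(C)C)C=O | intermediate (not isolated)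
27 | cyclised borate ester: all-cis ring, C6–O–Bpin, C5–OTBS (1S,3S,4S,5R,6R,8S) | C=C([C@H](CC=C(C)C)OC(C)=O)[C@@H]1C[C@@H]2O[C@]2(C)[C@H](O[Si](C)(C)C(C)(C)C)[C@@H]1OB3OC(C)(C)C(C)(C)O3 | intermediate (not isolated)
28 | all-cis cyclohexanol: C1 bears (3S)-3-acetoxy-6-methylhepta-1,5-dien-2-yl, C3/C4 oxirane, C5–OTBS, C6–OH (1S,3S,4S,5R,6R,8S) | C=C([C@H](CC=C(C)C)OC(C)=O)[C@@H]1C[C@@H]2O[C@]2(C)[C@H](O[Si](C)(C)C(C)(C)C)[C@@H]1O | intermediate
29 | C5,C6 cis-diol (1S,3S,4R,5R,6R,8S) | C=C([C@H](CC=C(C)C)OC(C)=O)[C@@H]1C[C@@H]2O[C@]2(C)[C@H](O)[C@@H]1O | intermediate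
30 | C6 mono-angelate of 29 | C=C([C@H](CC=C(C)C)OC(C)=O)[C@@H]1C[C@@H]2O[C@]2(C)[C@H](O)[C@@H]1OC(=O)/C(C)=C\C | intermediate (not isolated)
31 | CNP0188566.2: C8 acetate, C5 and C6 angelates, C3/C4 oxirane (1S,3S,4S,5R,6R,8S) | C=C([C@H](CC=C(C)C)OC(C)=O)[C@@H]1C[C@@H]2O[C@]2(C)[C@H](OC(=O)/C(C)=C\C)[C@@H]1OC(=O)/C(C)=C\C | target

Total step count: 18. Longest linear sequence: 14 steps (steps 1–6 and 11–18); steps 7–10 form the second branch.

Steps most likely to fail

Step 16 (key step). What may go wrong: Pd(0) may ionise the C8 allylic acetate (allylic substitution, or loss of boron from the 2-(borylmethyl)allyl acetate) in competition with oxidative addition at C–I, or the allylboronate may add to the wrong aldehyde face. Fallback: the order of events is changed so that palladium never meets an allylic acetate and the ring closure is triggered by an oxidation. It sets out from iodide 22, which still has the free C8 hydroxyl. Negishi coupling with the same borylmethylzinc reagent (Pd(PPh3)4, THF) should give the allylboronate alcohol F1, acetylation (Ac2O, pyridine, DMAP) the allylboronate acetate F2, and DDQ the primary alcohol F3. Dess–Martin oxidation of F3 then generates aldehyde 26, which cyclises through 27 and after work-up gives 28, where the route is rejoined.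

Step 12. What may go wrong: loss of regiocontrol in the hydrostannation (tin at C1), protodestannylation, or iodine-induced cyclisation of the C8 hydroxyl onto the prenyl double bond. Fallback: the iodoalkene is built by enone α-iodination and the C8 centre is reset by reagent control. It sets out from enynol 20. Red-Al trans-reduction of the propargylic alcohol should give the (E)-allylic alcohol F4, MnO2 the (E)-enone F5, and I2/pyridine (addition–elimination α-iodination) the (Z)-α-iodo enone F6 with iodine cis to C2. Reduction with (R)-Me-CBS and catecholborane then returns to iodide 22.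

Step 11. What may go wrong: competing O-alkylation or sulfonyl transfer to the alkoxide of the dianion, and slow displacement at the oxirane-bearing carbon. Fallback: the alkyne is attached as a monoanion and the C8 carbinol is made afterwards. It sets out from tosylate 10. Displacement with lithium (trimethylsilyl)acetylide 15 (THF/DMPU) should give the silylalkyne F7, K2CO3/MeOH the terminal alkyne F8, and lithiation followed by Weinreb amide 13 the ynone F9. Noyori transfer hydrogenation with the (S,S)-catalyst of step 9 then returns to enynol 20.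

Further compounds

F1 | step 16 | allylboronate alcohol: 22 with CH2Bpin in place of I (free C8–OH, C6–OPMB, C5–OTBS) | CC(C)=CC[C@H](O)/C(CB2OC(C)(C)C(C)(C)O2)=C/C[C@@H]1O[C@]1(C)[C@H](O[Si](C)(C)C(C)(C)C)COCc3ccc(OC)cc3
F2 | step 16 | allylboronate acetate: C8 acetate of F1 | CC(C)=CC[C@H](OC(C)=O)/C(CB2OC(C)(C)C(C)(C)O2)=C/C[C@@H]1O[C@]1(C)[C@H](O[Si](C)(C)C(C)(C)C)COCc3ccc(OC)cc3
F3 | step 16 | allylboronate primary alcohol: F2 without PMB | CC(C)=CC[C@H](OC(C)=O)/C(CB2OC(C)(C)C(C)(C)O2)=C/C[C@@H]1O[C@]1(C)[C@H](O[Si](C)(C)C(C)(C)C)CO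
F4 | step 12 | (E)-allylic alcohol: 20 with C1=C7 (E)-alkene in place of the alkyne | CC(C)=CC[C@H](O)/C=C/C[C@@H]1O[C@]1(C)[C@H](O[Si](C)(C)C(C)(C)C)COCc2ccc(OC)cc2
F5 | step 12 | (E)-enone: C8 ketone of F4 | CC(C)=CCC(=O)/C=C/C[C@@H]1O[C@]1(C)[C@H](O[Si](C)(C)C(C)(C)C)COCc2ccc(OC)cc2
F6 | step 12 | (Z)-α-iodo enone: F5 with iodine on C7, cis to C2 | CC(C)=CCC(=O)/C(I)=C/C[C@@H]1O[C@]1(C)[C@H](O[Si](C)(C)C(C)(C)C)COCc2ccc(OC)cc2
F7 | step 11 | silylalkyne: 10 with C≡C–SiMe3 in place of OTs | C[Si](C)(C)C#CC[C@@H]1O[C@]1(C)[C@H](O[Si](C)(C)C(C)(C)C)COCc2ccc(OC)cc2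
F8 | step 11 | terminal alkyne from F7 | C#CC[C@@H]1O[C@]1(C)[C@H](O[Si](C)(C)C(C)(C)C)COCc2ccc(OC)cc2
F9 | step 11 | ynone: C8 ketone corresponding to 20 | CC(C)=CCC(=O)C#CC[C@@H]1O[C@]1(C)[C@H](O[Si](C)(C)C(C)(C)C)COCc2ccc(OC)cc2
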